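**Retrosynthetic overview**
1. Key disconnection: the CH2–CH(Et) bond, made by a biomimetic vinylogous Michael (1,6-) addition between two but-1-enyl maleic anhydride monomers. The ring A monomer 8 (its CH2 activated as a tert-butyl acetate) is the donor and the ring B monomer 12 (propanoate side chain) is the acceptor.
2. Enabling feature: the CH(Et) carbon is δ to a carboxyl carbon of the C=C(CO2H)–CH(CO2H) unit (O=C–CH–C=CH–CH(Et)). That unit is a ring-opened 3-alkylidenesuccinic anhydride, i.e. the 1,6-adduct of a 3-(but-1-enyl)maleic anhydride (ring B). The CH2 is γ to a carbonyl of maleic anhydride ring A through the ring C=C, so it is a vinylogous enolate carbon.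
3. The one operation makes the C–C bond, the CH(Et) centre, the (Z)-trisubstituted alkene and, by α-protonation, the CH(CO2H) centre. TFA, water and warming then remove both tert-butyl groups, open ring B and expel the activating CO2H.
4. Both monomers come from dichloromaleic anhydride: diester, one Suzuki coupling to a common chlorodiene diester 4, then two Negishi couplings and saponification with ring closure.
5. Ring order: ring A (maleic anhydride) is closed in step 4 and kept. Ring B (maleic anhydride) is closed in step 6, becomes an alkylidenesuccinic anhydride in step 7 and is opened in step 8.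

Key step: step 7

Assumption: the sense of face selection by the quinine-derived squaramide cannot be predicted with certainty and is taken to be Si at the δ-carbon, its quinidine-derived pseudoenantiomer being used instead if the opposite sense were found; boronate 3 and the organozinc solutions 5 and 9 are taken as purchased.

Step 1
Reactants: 1 2,3-dichloromaleic anhydride
Product: 2 dimethyl (2Z)-2,3-dichlorobut-2-enedioate
Conditions: MeOH, H2SO4 (cat.), reflux
Reagents that add atoms: methanol, SMILES CO
Why: Acid-catalysed ring-opening methanolysis followed by Fischer esterification should give the diester, the cis arrangement of the two ester groups being inherited from the ring.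

Step 2
Reactants: 2 dimethyl (2Z)-2,3-dichlorobut-2-enedioate (1.5 equiv); 3 2-[(1E)-but-1-en-1-yl]-4,4,5,5-tetramethyl-1,3,2-dioxaborolane
Product: 4 dimethyl (2E)-2-[(1E)-but-1-en-1-yl]-3-chlorobut-2-enedioate (ester groups cis)
Conditions: Pd(OAc)2 (3 mol %), SPhos (6 mol %), CsF (3 equiv), THF, 50 °C
Reagents that add atoms: none
Why: Suzuki–Miyaura coupling of the activated β-chloro enoate (oxidative addition to zerovalent palladium, fluoride-assisted transmetalation, reductive elimination) should proceed with retention of both alkene geometries and stop at mono-coupling, because the boronate is limiting and the remaining, now dienylic, C–Cl bond is less reactive.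

Step 3
Reactants: 4 dimethyl (2E)-2-[(1E)-but-1-en-1-yl]-3-chlorobut-2-enedioate; 5 bromo(2-tert-butoxy-2-oxoethyl)zinc (2.2 equiv)
Product: 6 dimethyl (2Z)-2-[(1E)-but-1-en-1-yl]-3-(2-tert-butoxy-2-oxoethyl)but-2-enedioate
Conditions: Pd2(dba)3 (2.5 mol %), XPhos (10 mol %), THF, 45 °C; aq. NH4Cl work-up
Reagents that add atoms: none
Why: Negishi coupling of a Reformatsky-type zinc ester enolate with an activated vinyl chloride should replace chlorine with retention of the alkene geometry, the excess reagent allowing for deprotonation of the acidic CH2 of the product.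

Step 4
Reactants: 6 dimethyl (2Z)-2-[(1E)-but-1-en-1-yl]-3-(2-tert-butoxy-2-oxoethyl)but-2-enedioate
Product: 8 tert-butyl 2-[4-[(1E)-but-1-en-1-yl]-2,5-dioxo-2,5-dihydrofuran-3-yl]acetate, via maleic diacid 7 (not isolated)
Conditions: LiOH·H2O (3.5 equiv), THF/H2O 3:1, 0 °C to rt; 1 M HCl to pH 2, EtOAc; concentrate from toluene
Reagents that add atoms: lithium hydroxide, SMILES [Li+].[OH-]
Why: Saponification should cleave only the two methyl esters (the tert-butyl ester resists hydroxide), and on acidification the tetrasubstituted maleic diacid should close spontaneously to anhydride ring A.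

Step 5
Reactants: 4 dimethyl (2E)-2-[(1E)-but-1-en-1-yl]-3-chlorobut-2-enedioate; 9 bromo(3-tert-butoxy-3-oxopropyl)zinc (1.5 equiv)
Product: 10 dimethyl (2Z)-2-[(1E)-but-1-en-1-yl]-3-(3-tert-butoxy-3-oxopropyl)but-2-enedioate
Conditions: Pd2(dba)3 (2.5 mol %), XPhos (10 mol %), THF, 45 °C
Reagents that add atoms: none
Why: Negishi coupling of a β-zinc ester (zinc homoenolate) with the activated vinyl chloride should install the propanoate chain with retention of the alkene geometry.

Step 6
Reactants: 10 dimethyl (2Z)-2-[(1E)-but-1-en-1-yl]-3-(3-tert-butoxy-3-oxopropyl)but-2-enedioate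
Product: 12 tert-butyl 3-[4-[(1E)-but-1-en-1-yl]-2,5-dioxo-2,5-dihydrofuran-3-yl]propanoate, via maleic diacid 11 (not isolated)
Conditions: LiOH·H2O (2.5 equiv), THF/H2O 3:1, 0 °C to rt; 1 M HCl to pH 2, EtOAc; concentrate from toluene
Reagents that add atoms: lithium hydroxide, SMILES [Li+].[OH-]
Why: Selective saponification of the methyl esters and spontaneous closure of the tetrasubstituted maleic diacid on acidification should give anhydride ring B with the tert-butyl ester intact.

Step 7
Reactants: 8 tert-butyl 2-[4-[(1E)-but-1-en-1-yl]-2,5-dioxo-2,5-dihydrofuran-3-yl]acetate; 12 tert-butyl 3-[4-[(1E)-but-1-en-1-yl]-2,5-dioxo-2,5-dihydrofuran-3-yl]propanoate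
Product: 14 tert-butyl 3-[(3R,4Z)-4-[(2S)-2-[1-[4-[(1E)-but-1-en-1-yl]-2,5-dioxo-2,5-dihydrofuran-3-yl]-2-tert-butoxy-2-oxoethyl]butylidene]-2,5-dioxooxolan-3-yl]propanoate (epimer mixture at the ester-bearing CH), via ring B dienol 13 (not isolated)
Conditions: quinine-derived squaramide (3-[3,5-bis(trifluoromethyl)anilino]-4-[(9-deoxy-9-epi-quinin-9-yl)amino]cyclobut-3-ene-1,2-dione, 10 mol %), toluene, −20 °C, 12 in excess (2.5 equiv, the surplus recovered), 8 (1.0 equiv) added over 8 h; cold filtration through a short pad of silica gel to hold back the catalyst, then rapid chromatography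
Reagents that add atoms: none
Why: Proposed new method: the quinuclidine nitrogen of the catalyst deprotonates the CH2 of 8, which is acidified by its ester and, through the ring C=C, by a ring A carbonyl, and the ion-paired ring A dienolate adds through its exocyclic carbon to the butenyl terminus (δ-carbon) of 12, whose ring B carbonyl is bound by the squaramide N–H bonds, to give ring B dienol 13, held on the catalyst as its quinuclidinium dienolate ion pair, which is ketonised by proton transfer from a further molecule of 8 to its ring α-carbon (vinylogous Michael or 1,6-addition followed by α-protonation), so that the step is a pure addition of 8 to 12 and the catalyst is returned unchanged. The closest known reaction types are the amine-promoted biomimetic coupling of alkenyl(methyl)maleic anhydrides on the way to nonadrides, squaramide–cinchona-catalysed Michael additions of enolisable cyclic anhydrides, and bifunctional-catalyst 1,6-additions of malonates to para-quinone methides, in which the bound carbonyl and the attacked carbon are as far apart as here. No ring is closed: ring B changes from a maleic to a 3-alkylidenesuccinic anhydride, and the Z geometry of the new C=C follows from the s-trans diene conformation that the neighbouring ring substituent imposes. The CH(Et) centre is set by catalyst-controlled attack on the Si face of the δ-carbon (R in the target, formally S in 14 only because the ester raises the CIP rank of its neighbour), the ring CH centre (R) by protonation on the Si face of the α-carbon, which is the face opposite to the one covered by the catalyst and the newly attached ring A unit, and the ester-bearing carbon is left as an epimer mixture that is erased on decarboxylation. The step needs 1,6- over 1,4-addition, secured by the fully substituted ring C=C against the unhindered CH terminus; cross- over homo-coupling, secured by the far higher acidity of 8 than of the side-chain CH2 of 12 and by slow addition of 8 to excess 12; and α-protonation without later migration of the exocyclic C=C into the ring, secured by the weak amine base, the low temperature and the removal of the catalyst on cold silica.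

Step 8
Reactants: 14 tert-butyl 3-[(3R,4Z)-4-[(2S)-2-[1-[4-[(1E)-but-1-en-1-yl]-2,5-dioxo-2,5-dihydrofuran-3-yl]-2-tert-butoxy-2-oxoethyl]butylidene]-2,5-dioxooxolan-3-yl]propanoate
Product: 17 (2R)-2-[(1Z,3R)-3-[[4-[(1E)-but-1-en-1-yl]-2,5-dioxo-2,5-dihydrofuran-3-yl]methyl]-1-carboxypent-1-en-1-yl]pentanedioic acid, via bis-anhydride diacid 15 (not isolated), via ring-B-opened tetra-acid 16 (not isolated)
Conditions: TFA/CH2Cl2 1:3, 0 °C to rt; evaporate; MeCN/H2O 1:1, rt then 60 °C; lyophilise, reverse-phase HPLC (MeCN/H2O, 0.1 % HCO2H)
Reagents that add atoms: water, SMILES O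
Why: Acidolysis with TFA should remove both tert-butyl esters as 2-methylpropene without touching the anhydrides, water should then open the 3-alkylidenesuccinic anhydride ring B (which, unlike the tetrasubstituted maleic anhydride ring A, does not re-close in acidic water), and the ring A acetic acid, a vinylogous β-keto acid, should lose CO2 on warming through the ring A dienol to leave the CH2 group, no base being present that could epimerise the two stereocentres or move the alkene.

**Compound list**
1 | 3,4-dichlorofuran-2,5-dione (2,3-dichloromaleic anhydride) | O=C1OC(=O)C(Cl)=C1Cl | starting material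
2 | dimethyl (2Z)-2,3-dichlorobut-2-enedioate (dimethyl dichloromaleate) | COC(=O)/C(Cl)=C(/Cl)C(=O)OC | intermediate
3 | 2-[(1E)-but-1-en-1-yl]-4,4,5,5-tetramethyl-1,3,2-dioxaborolane | CC/C=C/B1OC(C)(C)C(C)(C)O1 | starting material
4 | dimethyl (2E)-2-[(1E)-but-1-en-1-yl]-3-chlorobut-2-enedioate (ester groups cis, maleate type) | CC/C=C/C(C(=O)OC)=C(\Cl)C(=O)OC | intermediate
5 | bromo(2-tert-butoxy-2-oxoethyl)zinc (Reformatsky reagent, solution in THF) | CC(C)(C)OC(=O)C[Zn]Br | starting material
6 | dimethyl (2Z)-2-[(1E)-but-1-en-1-yl]-3-(2-tert-butoxy-2-oxoethyl)but-2-enedioate | CC/C=C/C(C(=O)OC)=C(\CC(=O)OC(C)(C)C)C(=O)OC | intermediate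
7 | (2Z)-2-[(1E)-but-1-en-1-yl]-3-(2-tert-butoxy-2-oxoethyl)but-2-enedioic acid | CC/C=C/C(C(=O)O)=C(\CC(=O)OC(C)(C)C)C(=O)O | intermediate
8 | tert-butyl 2-[4-[(1E)-but-1-en-1-yl]-2,5-dioxo-2,5-dihydrofuran-3-yl]acetate (ring A monomer) | CC/C=C/C1=C(CC(=O)OC(C)(C)C)C(=O)OC1=O | intermediate
9 | bromo(3-tert-butoxy-3-oxopropyl)zinc (solution in THF) | CC(C)(C)OC(=O)CC[Zn]Br | starting material
10 | dimethyl (2Z)-2-[(1E)-but-1-en-1-yl]-3-(3-tert-butoxy-3-oxopropyl)but-2-enedioate | CC/C=C/C(C(=O)OC)=C(\CCC(=O)OC(C)(C)C)C(=O)OC | intermediate
11 | (2Z)-2-[(1E)-but-1-en-1-yl]-3-(3-tert-butoxy-3-oxopropyl)but-2-enedioic acid | CC/C=C/C(C(=O)O)=C(\CCC(=O)OC(C)(C)C)C(=O)O | intermediate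
12 | tert-butyl 3-[4-[(1E)-but-1-en-1-yl]-2,5-dioxo-2,5-dihydrofuran-3-yl]propanoate (ring B monomer) | CC/C=C/C1=C(CCC(=O)OC(C)(C)C)C(=O)OC1=O | intermediate
13 | ring B dienol of the 1,6-adduct: tert-butyl 3-[(4Z)-4-[(2S)-2-[1-[4-[(1E)-but-1-en-1-yl]-2,5-dioxo-2,5-dihydrofuran-3-yl]-2-tert-butoxy-2-oxoethyl]butylidene]-2-hydroxy-5-oxo-4,5-dihydrofuran-3-yl]propanoate (written in its neutral form; in the flask it is paired with the catalyst as the quinuclidinium dienolate; epimer mixture at the ester-bearing CH) | CC/C=C/C1=C(C(C(=O)OC(C)(C)C)[C@H](/C=C2\C(=O)OC(O)=C2CCC(=O)OC(C)(C)C)CC)C(=O)OC1=O | intermediate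
14 | tert-butyl 3-[(3R,4Z)-4-[(2S)-2-[1-[4-[(1E)-but-1-en-1-yl]-2,5-dioxo-2,5-dihydrofuran-3-yl]-2-tert-butoxy-2-oxoethyl]butylidene]-2,5-dioxooxolan-3-yl]propanoate (epimer mixture at the ester-bearing CH) | CC/C=C/C1=C(C(C(=O)OC(C)(C)C)[C@H](/C=C2\C(=O)OC(=O)[C@@H]2CCC(=O)OC(C)(C)C)CC)C(=O)OC1=O | intermediate
15 | 3-[(3R,4Z)-4-[(2S)-2-[carboxy[4-[(1E)-but-1-en-1-yl]-2,5-dioxo-2,5-dihydrofuran-3-yl]methyl]butylidene]-2,5-dioxooxolan-3-yl]propanoic acid (epimer mixture at the carboxy-bearing CH) | CC/C=C/C1=C(C(C(=O)O)[C@H](/C=C2\C(=O)OC(=O)[C@@H]2CCC(=O)O)CC)C(=O)OC1=O | intermediate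
16 | (2R)-2-[(1Z,3S)-3-[carboxy[4-[(1E)-but-1-en-1-yl]-2,5-dioxo-2,5-dihydrofuran-3-yl]methyl]-1-carboxypent-1-en-1-yl]pentanedioic acid (epimer mixture at the carboxy-bearing CH) | CC/C=C/C1=C(C(C(=O)O)[C@H](/C=C(\C(=O)O)[C@@H](CCC(=O)O)C(=O)O)CC)C(=O)OC1=O | intermediate
17 | (2R)-2-[(1Z,3R)-3-[[4-[(1E)-but-1-en-1-yl]-2,5-dioxo-2,5-dihydrofuran-3-yl]methyl]-1-carboxypent-1-en-1-yl]pentanedioic acid | CC/C=C/C1=C(C[C@H](/C=C(\C(=O)O)[C@@H](CCC(=O)O)C(=O)O)CC)C(=O)OC1=O | target

**Step count and risks**
Total step count: 8. Longest linear sequence: 6 steps (steps 1, 2, 3, 4, 7, 8; the branch through steps 5 and 6 is equally long).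

Steps most likely to fail:

1. Step 7 (Proposed new method). What may go wrong:
   - weak or reversed face discrimination at the δ-carbon;
   - unselective protonation at the ring carbon of ring B;
   - homo-coupling of 8;
   - drift of the exocyclic double bond into ring B;
   - intramolecular C-acylation of ring B by the re-formed ester-stabilised anion.

   Fallback (known chemistry), setting out from 8 and 12 and returning at 14: the two anhydrides are coupled without a chiral catalyst under the catalytic triethylamine/MgCl2 conditions known for the biomimetic dimerisation of alkenylmaleic anhydrides, with 12 in excess. This gives the stereorandom adduct tert-butyl 3-[(4Z)-4-[2-[1-[4-[(1E)-but-1-en-1-yl]-2,5-dioxo-2,5-dihydrofuran-3-yl]-2-tert-butoxy-2-oxoethyl]butylidene]-2,5-dioxooxolan-3-yl]propanoate F1. Compound 14 is then isolated from F1 by preparative chromatography on a chiral stationary phase. The fraction epimeric at the ring CH is recycled by brief triethylamine-catalysed enolisation of ring B and renewed separation.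

2. Step 8. What may go wrong: epimerisation of the ring B CH centre, or migration of the exocyclic double bond into the ring, while ring B is still an anhydride under acid and heat; decarboxylation may also be sluggish.

   Fallback, setting out from 14 and returning at 16: ring B is opened first with water under neutral conditions (THF/H2O, rt) to the diacid (2R,3Z)-2-(3-tert-butoxy-3-oxopropyl)-3-[(2S)-2-[1-[4-[(1E)-but-1-en-1-yl]-2,5-dioxo-2,5-dihydrofuran-3-yl]-2-tert-butoxy-2-oxoethyl]butylidene]butanedioic acid F2. In F2 the former ring carbon is α only to a free carboxyl group and is no longer readily enolised. TFA/CH2Cl2 then removes the two tert-butyl groups to give 16, which is decarboxylated by warming in aqueous acetonitrile as in the route.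

3. Step 4. What may go wrong: under hydroxide the acidic methylene of triester 6 is deprotonated, so that the double bond wanders out of the ring-forming position (aconitate-type isomerisation) or the resulting anion resists saponification.

   Fallback, setting out from 4 and returning at 8: the order is reversed so that base never meets this methylene. Chlorodiene diester 4 is saponified and closed (LiOH·H2O, THF/H2O; then HCl) to 3-[(1E)-but-1-en-1-yl]-4-chlorofuran-2,5-dione F3. F3 is then coupled under neutral Migita–Kosugi–Stille conditions (Pd2(dba)3, P(t-Bu)3, dioxane) with tert-butyl 2-(tributylstannyl)acetate to give 8 directly.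

Further compounds
F1 | step 7 | tert-butyl 3-[(4Z)-4-[2-[1-[4-[(1E)-but-1-en-1-yl]-2,5-dioxo-2,5-dihydrofuran-3-yl]-2-tert-butoxy-2-oxoethyl]butylidene]-2,5-dioxooxolan-3-yl]propanoate (all stereoisomers at the three sp3 centres) | CC/C=C/C1=C(C(C(=O)OC(C)(C)C)C(/C=C2\C(=O)OC(=O)C2CCC(=O)OC(C)(C)C)CC)C(=O)OC1=O
F2 | step 8 | (2R,3Z)-2-(3-tert-butoxy-3-oxopropyl)-3-[(2S)-2-[1-[4-[(1E)-but-1-en-1-yl]-2,5-dioxo-2,5-dihydrofuran-3-yl]-2-tert-butoxy-2-oxoethyl]butylidene]butanedioic acid (epimer mixture at the ester-bearing CH) | CC/C=C/C1=C(C(C(=O)OC(C)(C)C)[C@H](/C=C(\C(=O)O)[C@@H](CCC(=O)OC(C)(C)C)C(=O)O)CC)C(=O)OC1=O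
F3 | step 4 | 3-[(1E)-but-1-en-1-yl]-4-chlorofuran-2,5-dione | CC/C=C/C1=C(Cl)C(=O)OC1=O
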